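## Analysis of the target

The target 22 is an isoflavan, numbered in the usual way (ring C: O1, C2, C3, C4; ring A: C4a, C5 to C8, C8a; ring B: C1' to C6'). Ring A is a fully differentiated phloroglucinol: the ring C oxygen sits on C8a, a formyl group on C8, a free hydroxyl on C7, hydrogen on C6 and a methyl ether on C5. Ring B is a 2',4'-dihydroxyphenyl group with a prenyl substituent on C3', between the two hydroxyls. C3 is the only stereocentre and is (R) (ranking C2 > C1' > C4 > H); as an isolated benzylic methine it has no neighbour to relay from and must be set by a reagent or catalyst. The sensitive elements are the aryl aldehyde, three free phenols and the prenyl olefin flanked by two phenols, which closes to a dimethylchroman under strong acid and excludes hydrogenation and hydrogenolysis. Beyond the stereocentre there are three selectivity problems: the formyl group must go to C8 and not to the equally activated C6, O7 must be told from O5, and ring B needs three contiguous substituents in a fixed order. The strategy rests on C4 being an unsubstituted methylene on C4a, next to the oxygen-bearing C8a. O1, C8a, C4a and C4 are then the four atoms of a ring A ortho-quinone methide, and C3 and C2 are the α-carbon and carboxyl carbon of a ring B arylacetic acid. Their union as a formal [4+2] gives ring C as a lactone with C3 set, and the lactone oxygen, once freed as the C8a phenol, later steers the formyl group to C8.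

## Retrosynthetic reasoning

22 ⇒ 21. The last bonds cut are the acetal C–O bonds of the two ring B methoxymethyl (MOM) ethers. These ethers are needed earlier as directing groups for lithiation and must survive organolithium, hydride, Mitsunobu and Lewis acid steps. Removing them last exposes the prenylresorcinol to acid only once and briefly.

21 ⇒ 20. The O7–CH3 bond is cut next (forward: a demethylation). In 20 the C8 aldehyde has two ortho oxygens, O1 and O7, but only O7 carries a methyl group open to SN2 attack by a halide. O5 is para to the aldehyde and cannot chelate. This lets ring A travel through the route as a plain dimethyl ether derived from 1, with no early differentiation of two phenols.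

20 ⇒ 19. Ring C is opened at O1–C2. The cut looks wasteful because the ring is made in the key step, but it provides the free C8a hydroxyl of 19 and 17. The forward reaction is an intramolecular Mitsunobu etherification of a primary alcohol by a salicylaldehyde-type phenol, which does not touch C3.

19 ⇒ 17 (through 18). The C8–CHO bond is cut. With the C8a phenol free, C8 is its only unsubstituted ortho position, so a phenoxide-directed, magnesium-templated formylation cannot reach C6. On the closed chroman no such distinction exists. The forward step must tolerate the primary alcohol, the MOM ethers and the olefin.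

17 ⇒ 16. The diol is the reduction product of dihydrocoumarin 16: C2 changes oxidation level and the acyl–O1 bond is cleaved. The reduction also removes the acidity of C3–H, so it follows the key step directly.

16 ⇒ 13 + 4 (through 14 and 15). The C3–C4 and C2–O1 bonds are cut together. This is preferred to a C3–C1' cut because both fragments are then simple, C4 needs no stereocontrol, and the union creates the only stereocentre under catalyst control while closing ring C. In the forward direction acid 13 is activated as mixed anhydride 14 and converted by a chiral isothiourea into an ammonium enolate. Base releases quinone methide 15 from sulfone 4. Conjugate addition forms C3–C4 and lactonisation forms C2–O1.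

4 ⇒ 2 ⇒ 1 and 3. The C–S bond of the sulfone is cut to salicyl alcohol 2 and sulfinate 3, and 2 comes from aldehyde 1 by reduction. The aldehyde carbon of 1 becomes C4, and its three oxygens map onto O1, O7 and O5, so the regiochemistry of ring A is bought.

13 ⇒ 12 ⇒ 11. The acid comes from ester 12, and the C1'–CH2 bond is cut to aryl iodide 11 and a zinc ester enolate. A palladium-catalysed coupling installs the two-carbon chain in one step and avoids a multistep homologation of an aldehyde.

11 ⇒ 9 (through 10) ⇒ 6 and 7 (through 8) ⇒ 5. The C–I bond and the C3'–prenyl bond are both traced to directed lithiation. In 6 the position between the two MOM ethers is lithiated first and takes the prenyl group from 7. With that position filled, the next lithiation (10) can only occur ortho to one MOM ether, which is C1' of the future ring B. Compound 6 is the bis-MOM ether of resorcinol 5.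

## Alternatives that were turned down

Alternative 1: Ring B is taken apart instead of ring C. The bonds C5'–C6', C2'–C3', C4'–C5' and C1'–C2' are traced to a photochemical benzannulation between diazo enone A2, which already carries the chroman with C3 in place, and the prenylated siloxyalkyne A3. Forward, irradiation triggers a Wolff shift (C5'–C6'), the ketene adds the alkyne (C2'–C3', C4'–C5'), and four-electron opening followed by six-electron closure (C1'–C2') gives isoflavan A1.
- For: the substitution pattern of ring B follows from the mechanism without directed metalation, the two ring B oxygens emerge differentiated (free 2'-hydroxyl, silylated 4'-oxygen), and C3 is not acidic in the product. On these points it is stronger than the chosen route, whose ring B depends on two successive lithiations.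
- Against: the ring being built is the one that cheap resorcinol 5 already supplies, and the hard problems stay outside the key step.
  - C3 must be set in a separate asymmetric operation and carried through A2, where C3–H is γ to the enone and open to vinylogous enolisation.
  - A2 and A3 each need several steps of specialised chemistry.
  - The photolysis must spare a prenyl olefin that can intercept ketenes and carbenes.
  - After A1 the formyl group has to go onto a closed chroman in which C6 and C8 are both open and the free 2'-phenol also activates C5'.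
- Comparison: the chosen strategy offers a key step that makes the stereocentre and ring C together from two short fragments and, through the phenol of 17, a structural answer to the C8 problem.

Alternative 2: The bonds C3–C1' and C4–O2' are cut, giving chromene A5 and ortho-iodophenol A6. Forward, a palladium-catalysed oxyarylation under a chiral bisphosphine with a silver base adds the aryl group to C3 and closes the phenol oxygen onto C4, giving the cis-fused pterocarpan A4. Its benzylic C4–O bond is then cleaved reductively to free the 2'-phenol and the C4 methylene.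
- For: two very short fragments, strong precedent for the racemic ring construction, automatic cis fusion and a configurationally robust C3. On convergence and step count to the isoflavan skeleton it is at least as strong as the chosen route.
- Against:
  - Enantioface selection in the carbopalladation of a 2H-chromene under cationic conditions is poorly developed, so C3 rests on the weakest part of the precedent.
  - A second stereocentre (C4) is made only to be erased.
  - The benzylic C–O cleavage cannot be a hydrogenolysis because of the prenyl olefin, and dissolving-metal or ionic-hydrogenation substitutes threaten the olefin or the prenylphenol.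
  - A6 combines a free phenol and a prenyl group under electrophilic divalent palladium and silver, which favours oxidative cyclisation onto the olefin.
  - C8 formylation again has to be done on a closed chroman without a directing phenol.
- Comparison: the chosen strategy offers a better understood stereochemical model (a catalyst-bound enolate with one face covered), no redox manipulation of a benzylic ether, and the directed formylation.

Alternative 3: The bonds C4–C4a and C2–O1 are cut and C3–H is treated as a bond to be formed. The symmetric aldehyde A8 and 2-arylacrolein A9 combine under a chiral phosphoric acid: a free ring carbon of A8 adds to the methylene of A9 (C4–C4a), the enol is protonated at C3 under catalyst control, and the neighbouring hydroxyl closes onto the aldehyde carbon to give lactol A7.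
- For: this is the shortest route by a wide margin. Ring A arrives with formyl, free hydroxyl and methyl ether in their final places, the symmetry of A8 removes both the C6/C8 and the O5/O7 questions, and only deoxygenation at C2 and MOM removal remain. On step economy and ring A regiochemistry it is clearly stronger than the chosen route.
- Against:
  - The nucleophile is a formyl-deactivated, doubly hydrogen-bonded arene, weak at carbon and able to react at oxygen or twice.
  - The stereocentre is made by proton transfer, the least reliable mode of control.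
  - A7 stays in equilibrium with an open α-aryl aldehyde whose C3–H is more labile than that of lactone 16, in the presence of the acid that set it.
  - Deoxygenation of the lactol carbon has to distinguish C2 from the C8 aldehyde and spare the MOM ethers and the olefin.
  - A9 polymerises readily.
- Comparison: the chosen strategy accepts more steps but sets C3 in a carbon–carbon bond-forming event and leaves the labile oxidation level by a hydride reduction that faces no second carbonyl group.

Key step: step 8

Remark on the chemistry: the target is read as (3R). Both antipodes of the isothiourea HyperBTM are taken to be purchasable, and the (2S,3R) form is the one that the accepted facial model assigns to the (3R) series. The descriptor R holds from 16 to 22 because the ranking C2 > C1' > C4 > H never changes.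

## Route

Step 1
Reactants: 1 2-hydroxy-4,6-dimethoxybenzaldehyde
Product: 2 2-(hydroxymethyl)-3,5-dimethoxyphenol
Conditions: NaBH4, MeOH/THF, 0 °C; pH 7 phosphate work-up, crude used directly
Reagents that add atoms: none
Why: Borohydride reduction of an aryl aldehyde. The salicyl alcohol ionises easily at the benzylic carbon, so it is kept cold and neutral and taken on without storage.

Step 2
Reactants: 2 2-(hydroxymethyl)-3,5-dimethoxyphenol; 3 sodium p-toluenesulfinate
Product: 4 3,5-dimethoxy-2-[(4-methylbenzenesulfonyl)methyl]phenol
Conditions: p-TolSO2Na (1.5 equiv), HCO2H/H2O, rt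
Reagents that add atoms: none
Why: Acid-promoted loss of water gives the methoxy-stabilised benzylic cation (protonated quinone methide), which the sulfinate captures at sulfur; this is the sulfinate substitution of ortho-hydroxybenzyl alcohols. Excess sulfinate and dilution should suppress Friedel–Crafts self-condensation, and the sulfone is a storable quinone methide precursor.

Step 3
Reactants: 5 resorcinol
Product: 6 1,3-bis(methoxymethoxy)benzene
Conditions: NaH, MOMCl, DMF, 0 °C → rt
Reagents that add atoms: chloromethyl methyl ether, COCCl
Why: Double Williamson-type O-alkylation of the bis-phenoxide. The MOM groups serve later as ortho-directing groups.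

Step 4
Reactants: 6 1,3-bis(methoxymethoxy)benzene; 7 prenyl bromide
Product: 9 1,3-bis(methoxymethoxy)-2-(3-methylbut-2-en-1-yl)benzene, via aryllithium 8 (not isolated)
Conditions: n-BuLi, THF, 0 °C → rt; then 7, −78 °C → rt
Reagents that add atoms: none
Why: Directed ortho-metalation: the position between the two MOM ethers is the most acidic and doubly coordinated, so lithiation is specific for it. The aryllithium then displaces bromide from the primary allylic carbon of 7 (SN2), placing the prenyl group between the two oxygens.

Step 5
Reactants: 9 1,3-bis(methoxymethoxy)-2-(3-methylbut-2-en-1-yl)benzene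
Product: 11 1-iodo-2,4-bis(methoxymethoxy)-3-(3-methylbut-2-en-1-yl)benzene, via aryllithium 10 (not isolated)
Conditions: n-BuLi, TMEDA, Et2O, −40 → 0 °C; then I2, THF, −78 °C; aq. Na2S2O3
Reagents that add atoms: iodine, [I][I]
Why: Second directed ortho-metalation: with the doubly flanked position filled, a MOM ether delivers the base to the adjacent ring carbon (the two such positions are equivalent) and iodine traps the aryllithium. Ring lithiation through the complex-induced proximity effect should outrun deprotonation of the prenyl methylene at low temperature.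

Step 6
Reactants: 11 1-iodo-2,4-bis(methoxymethoxy)-3-(3-methylbut-2-en-1-yl)benzene
Product: 12 ethyl 2-[2,4-bis(methoxymethoxy)-3-(3-methylbut-2-en-1-yl)phenyl]acetate
Conditions: BrZnCH2CO2Et (from BrCH2CO2Et and Zn dust, THF), Pd(dba)2 (2 mol %), P(t-Bu)3 (2 mol %), THF, rt → 50 °C
Reagents that add atoms: bromo(2-ethoxy-2-oxoethyl)zinc, CCOC(=O)C[Zn]Br
Why: Palladium-catalysed coupling of a Reformatsky reagent with an aryl halide (Negishi-type ester α-arylation): oxidative addition of the C–I bond to zerovalent palladium, transmetalation from zinc and reductive elimination. The neutral zinc enolate tolerates the MOM ethers and the olefin and is arylated once only.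

Step 7
Reactants: 12 ethyl 2-[2,4-bis(methoxymethoxy)-3-(3-methylbut-2-en-1-yl)phenyl]acetate
Product: 13 2-[2,4-bis(methoxymethoxy)-3-(3-methylbut-2-en-1-yl)phenyl]acetic acid
Conditions: LiOH·H2O, THF/MeOH/H2O, rt; then cold 0.5 M HCl to pH 4
Reagents that add atoms: lithium hydroxide, [Li+].[OH-]
Why: Saponification of an unhindered ethyl ester. MOM ethers and olefin are inert to base, and acidification is stopped at pH 4 in the cold to keep the acetals intact.

Step 8
Reactants: 13 2-[2,4-bis(methoxymethoxy)-3-(3-methylbut-2-en-1-yl)phenyl]acetic acid; 4 3,5-dimethoxy-2-[(4-methylbenzenesulfonyl)methyl]phenol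
Product: 16 (3R)-3-[2,4-bis(methoxymethoxy)-3-(3-methylbut-2-en-1-yl)phenyl]-5,7-dimethoxychroman-2-one, via mixed pivalic anhydride 14 (not isolated), via ortho-quinone methide 15 (not isolated)
Conditions: 13 (1.0 equiv), t-BuCOCl, i-Pr2NEt, CH2Cl2, 0 °C; then (2S,3R)-HyperBTM [(2S,3R)-3-isopropyl-2-phenyl-3,4-dihydro-2H-benzo[4,5]thiazolo[3,2-a]pyrimidine] (10 mol %), 4 (1.3 equiv), Cs2CO3, −40 → −10 °C; cold filtration through silica, crude 16 reduced at once
Reagents that add atoms: none
Why: Anhydride 14 acylates N1 of the isothiourea, and deprotonation of the acyl isothiouronium gives the (Z)-ammonium enolate, held coplanar with the catalyst by a 1,5 oxygen–sulfur contact; in parallel Cs2CO3 expels sulfinate from the phenoxide of 4 and releases 15, whose concentration stays low because the base is heterogeneous and the elimination is reversible. The enolate α-carbon (C3) adds to the exocyclic methylene of 15 (C4) in a 1,4-addition driven by rearomatisation of ring A, and the C8a phenoxide so formed attacks the acyl isothiouronium carbon (C2), closing ring C by 6-exo-trig acyl substitution and returning the catalyst. The closest known reaction type is the isothiourea- or carbene-catalysed formal [4+2] annulation of acid-derived enolates with quinone methides made in situ, giving 3,4-dihydrocoumarins; the present case differs only in that the methide carbon is unsubstituted, so C3 is the single stereocentre. C3 is set by the catalyst: the pseudoaxial C2 phenyl group of (2S,3R)-HyperBTM covers one face of the enolate, so C4 bonds to the Re face of C3, which corresponds to (3R) with the ranking C2 > C1' > C4 > H. The step needs facial selectivity at the enolate only, since the methylene terminus is not prochiral, and C-alkylation ahead of O-acylation of the phenoxide of 4; the first comes from the catalyst, the second from the fast loss of sulfinate from the doubly methoxy-stabilised system. The acidic C3–H of 16 is protected by the low temperature, by the electron-rich and therefore poorly leaving C8a aryloxide, which disfavours re-entry of the catalyst into the lactone, and by immediate reduction in step 9.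

Step 9
Reactants: 16 (3R)-3-[2,4-bis(methoxymethoxy)-3-(3-methylbut-2-en-1-yl)phenyl]-5,7-dimethoxychroman-2-one
Product: 17 2-[(2R)-2-[2,4-bis(methoxymethoxy)-3-(3-methylbut-2-en-1-yl)phenyl]-3-hydroxypropyl]-3,5-dimethoxyphenol
Conditions: LiAlH4, THF, −40 → 0 °C; aq. sodium potassium tartrate
Reagents that add atoms: none
Why: Hydride reduction of an aryl ester: two fast hydride transfers take C2 to the primary alkoxide and release the C8a phenoxide, so no enolisable carbonyl stage persists and C3 keeps its configuration. MOM ethers, aryl methyl ethers and the isolated olefin are untouched.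

Step 10
Reactants: 17 2-[(2R)-2-[2,4-bis(methoxymethoxy)-3-(3-methylbut-2-en-1-yl)phenyl]-3-hydroxypropyl]-3,5-dimethoxyphenol
Product: 19 3-[(2R)-2-[2,4-bis(methoxymethoxy)-3-(3-methylbut-2-en-1-yl)phenyl]-3-hydroxypropyl]-2-hydroxy-4,6-dimethoxybenzaldehyde, via hydroxymethyl intermediate 18 (not isolated)
Conditions: MgCl2, Et3N, (CH2O)n, MeCN, 70 °C; aq. NH4Cl
Reagents that add atoms: formaldehyde (from paraformaldehyde), C=O
Why: Magnesium-mediated ortho-formylation of a phenol (Casnati–Skattebøl): the magnesium phenoxide delivers formaldehyde to the ortho carbon, and the benzylic alkoxide of 18 transfers hydride to a second formaldehyde. C8 is the only free ortho position of the C8a phenol, so the regiochemistry is fixed; C6 (para) is not reached by the chelate, and ring B has no free phenol.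

Step 11
Reactants: 19 3-[(2R)-2-[2,4-bis(methoxymethoxy)-3-(3-methylbut-2-en-1-yl)phenyl]-3-hydroxypropyl]-2-hydroxy-4,6-dimethoxybenzaldehyde
Product: 20 (3R)-3-[2,4-bis(methoxymethoxy)-3-(3-methylbut-2-en-1-yl)phenyl]-5,7-dimethoxychroman-8-carbaldehyde
Conditions: PPh3, DIAD, THF, 0 °C → rt
Reagents that add atoms: none
Why: Intramolecular Mitsunobu etherification: the primary alcohol is activated as the alkoxyphosphonium ion and displaced by the acidic salicylaldehyde-type phenol in a 6-exo-tet closure that re-forms O1–C2. C3 is not a reacting centre, so its configuration is retained.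

Step 12
Reactants: 20 (3R)-3-[2,4-bis(methoxymethoxy)-3-(3-methylbut-2-en-1-yl)phenyl]-5,7-dimethoxychroman-8-carbaldehyde
Product: 21 (3R)-3-[2,4-bis(methoxymethoxy)-3-(3-methylbut-2-en-1-yl)phenyl]-7-hydroxy-5-methoxychroman-8-carbaldehyde
Conditions: MgI2 (anhydrous), Et2O/toluene, 60 °C; aq. NH4Cl/Na2S2O3
Reagents that add atoms: none
Why: Chelation-controlled demethylation: magnesium bridges the aldehyde oxygen and the ortho ether oxygen, and iodide removes the methyl group by SN2. O7–CH3 is the only methyl ether ortho to the aldehyde; O5 is para and cannot chelate, and attack at the β-branched C2 of the ring ether is far slower than at methyl.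

Step 13
Reactants: 21 (3R)-3-[2,4-bis(methoxymethoxy)-3-(3-methylbut-2-en-1-yl)phenyl]-7-hydroxy-5-methoxychroman-8-carbaldehyde
Product: 22 (3R)-3-[2,4-dihydroxy-3-(3-methylbut-2-en-1-yl)phenyl]-7-hydroxy-5-methoxychroman-8-carbaldehyde
Conditions: 3 M aq. HCl, MeOH, 40 °C
Reagents that add atoms: none
Why: Acid-catalysed transacetalisation of the two aryl MOM ethers to dimethoxymethane in methanol. Mild acid and moderate temperature are chosen so that deprotection outpaces cyclisation of the prenyl group onto the neighbouring phenols; any dimethyl acetal of the aldehyde reverts in the aqueous medium.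

## Compound list

1 | 2-hydroxy-4,6-dimethoxybenzaldehyde | COc1cc(O)c(C=O)c(OC)c1 | starting material
2 | 2-(hydroxymethyl)-3,5-dimethoxyphenol | COc1cc(O)c(CO)c(OC)c1 | intermediate
3 | sodium p-toluenesulfinate | Cc1ccc(S(=O)[O-])cc1.[Na+] | starting material
4 | 3,5-dimethoxy-2-[(4-methylbenzenesulfonyl)methyl]phenol | COc1cc(O)c(CS(=O)(=O)c2ccc(C)cc2)c(OC)c1 | intermediate
5 | resorcinol (benzene-1,3-diol) | Oc1cccc(O)c1 | starting material
6 | 1,3-bis(methoxymethoxy)benzene | COCOc1cccc(OCOC)c1 | intermediate
7 | prenyl bromide (1-bromo-3-methylbut-2-ene) | CC(C)=CCBr | starting material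
8 | [2,6-bis(methoxymethoxy)phenyl]lithium (formed in the flask, not isolated) | [Li]c1c(OCOC)cccc1OCOC | intermediate
9 | 1,3-bis(methoxymethoxy)-2-(3-methylbut-2-en-1-yl)benzene | COCOc1cccc(OCOC)c1CC=C(C)C | intermediate
10 | [2,4-bis(methoxymethoxy)-3-(3-methylbut-2-en-1-yl)phenyl]lithium (formed in the flask, not isolated) | [Li]c1ccc(OCOC)c(CC=C(C)C)c1OCOC | intermediate
11 | 1-iodo-2,4-bis(methoxymethoxy)-3-(3-methylbut-2-en-1-yl)benzene | COCOc1ccc(I)c(OCOC)c1CC=C(C)C | intermediate
12 | ethyl 2-[2,4-bis(methoxymethoxy)-3-(3-methylbut-2-en-1-yl)phenyl]acetate | CCOC(=O)Cc1ccc(OCOC)c(CC=C(C)C)c1OCOC | intermediate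
13 | 2-[2,4-bis(methoxymethoxy)-3-(3-methylbut-2-en-1-yl)phenyl]acetic acid | OC(=O)Cc1ccc(OCOC)c(CC=C(C)C)c1OCOC | intermediate
14 | 2-[2,4-bis(methoxymethoxy)-3-(3-methylbut-2-en-1-yl)phenyl]acetic pivalic anhydride (formed in the flask, not isolated) | CC(C)(C)C(=O)OC(=O)Cc1ccc(OCOC)c(CC=C(C)C)c1OCOC | intermediate
15 | 3,5-dimethoxy-6-methylidenecyclohexa-2,4-dien-1-one (formed in the flask, not isolated) | COC1=CC(=O)C(=C)C(OC)=C1 | intermediate
16 | (3R)-3-[2,4-bis(methoxymethoxy)-3-(3-methylbut-2-en-1-yl)phenyl]-5,7-dimethoxychroman-2-one | COc1cc(OC)cc2c1C[C@H](c1ccc(OCOC)c(CC=C(C)C)c1OCOC)C(=O)O2 | intermediate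
17 | 2-[(2R)-2-[2,4-bis(methoxymethoxy)-3-(3-methylbut-2-en-1-yl)phenyl]-3-hydroxypropyl]-3,5-dimethoxyphenol | COc1cc(OC)c(C[C@@H](CO)c2ccc(OCOC)c(CC=C(C)C)c2OCOC)c(O)c1 | intermediate
18 | 2-[(2R)-2-[2,4-bis(methoxymethoxy)-3-(3-methylbut-2-en-1-yl)phenyl]-3-hydroxypropyl]-6-(hydroxymethyl)-3,5-dimethoxyphenol (formed in the flask, not isolated) | COc1cc(OC)c(C[C@@H](CO)c2ccc(OCOC)c(CC=C(C)C)c2OCOC)c(O)c1CO | intermediate
19 | 3-[(2R)-2-[2,4-bis(methoxymethoxy)-3-(3-methylbut-2-en-1-yl)phenyl]-3-hydroxypropyl]-2-hydroxy-4,6-dimethoxybenzaldehyde | COc1cc(OC)c(C[C@@H](CO)c2ccc(OCOC)c(CC=C(C)C)c2OCOC)c(O)c1C=O | intermediate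
20 | (3R)-3-[2,4-bis(methoxymethoxy)-3-(3-methylbut-2-en-1-yl)phenyl]-5,7-dimethoxychroman-8-carbaldehyde | COc1cc(OC)c(C=O)c2c1C[C@H](c1ccc(OCOC)c(CC=C(C)C)c1OCOC)CO2 | intermediate
21 | (3R)-3-[2,4-bis(methoxymethoxy)-3-(3-methylbut-2-en-1-yl)phenyl]-7-hydroxy-5-methoxychroman-8-carbaldehyde | COc1cc(O)c(C=O)c2c1C[C@H](c1ccc(OCOC)c(CC=C(C)C)c1OCOC)CO2 | intermediate
22 | (3R)-3-[2,4-dihydroxy-3-(3-methylbut-2-en-1-yl)phenyl]-7-hydroxy-5-methoxychroman-8-carbaldehyde | COc1cc(O)c(C=O)c2c1C[C@H](c1ccc(O)c(CC=C(C)C)c1O)CO2 | target

## Step count and least certain steps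

Total step count: 13. Longest linear sequence: 11 steps (steps 3 to 13, from resorcinol 5); the ring A branch (steps 1 and 2) joins at step 8.

**Step 8 (key step).** Most likely to go wrong:
- erosion of enantiomeric purity, through enolisation of C3 in the lactone by carbonate or through reversible reopening of the lactone by the catalyst;
- incomplete facial discrimination, because the ortho MOM-oxy group twists the aryl ring out of the enolate plane;
- oligomerisation of the unsubstituted quinone methide;
- O-acylation of the phenoxide of 4 before sulfinate is lost.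

Should only the sense of induction be opposite to the model, the (2R,3S) catalyst would be used. The fallback for the other failures replaces catalysis by an auxiliary-controlled alkylation; it sets out from 13 and 1 and returns at 17. Acid 13 is activated as 14 and treated with the lithium salt of (R)-4-benzyl-1,3-oxazolidin-2-one to give (4R)-4-benzyl-3-{2-[2,4-bis(methoxymethoxy)-3-(3-methylbut-2-en-1-yl)phenyl]acetyl}-1,3-oxazolidin-2-one F1. Aldehyde 1 is silylated (t-BuMe2SiCl, imidazole) to 2-[(tert-butyldimethylsilyl)oxy]-4,6-dimethoxybenzaldehyde F2, reduced with NaBH4 to {2-[(tert-butyldimethylsilyl)oxy]-4,6-dimethoxyphenyl}methanol F3 and converted with MsCl, Et3N and LiCl into tert-butyl[2-(chloromethyl)-3,5-dimethoxyphenoxy]dimethylsilane F4, used crude. Enolisation of F1 with NaN(SiMe3)2 at −78 °C and alkylation with F4 should give (4R)-4-benzyl-3-[(2R)-2-[2,4-bis(methoxymethoxy)-3-(3-methylbut-2-en-1-yl)phenyl]-3-{2-[(tert-butyldimethylsilyl)oxy]-4,6-dimethoxyphenyl}propanoyl]-1,3-oxazolidin-2-one F5, because the benzyl group of the (R)-auxiliary covers the Si face of the chelated (Z)-enolate. LiBH4 removes the auxiliary reductively to give (2R)-2-[2,4-bis(methoxymethoxy)-3-(3-methylbut-2-en-1-yl)phenyl]-3-{2-[(tert-butyldimethylsilyl)oxy]-4,6-dimethoxyphenyl}propan-1-ol F6, and Bu4NF cleaves the aryl silyl ether to give 17.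

**Step 5.** Most likely to go wrong: competing deprotonation at the prenyl methylene, which is both benzylic and allylic and flanked by two coordinating ethers, followed by iodination or olefin migration there. The fallback replaces the carbanion by an electrophilic aromatic substitution and runs from 9 directly to 11: N-iodosuccinimide in MeCN at 0 °C in the dark over solid NaHCO3. The ring carbon ortho to one alkoxy group and para to the other is strongly activated, and iodonium formation at the olefin is reversible without an added nucleophile. No new compound is involved.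

**Step 10.** Most likely to go wrong: involvement of the free primary alcohol (hemiformal formation, magnesium alkoxide hydride transfer), slow reaction at the doubly flanked C8, and loss of MOM groups to MgCl2 at 70 °C. The fallback masks the alcohol; it sets out from 17 and returns at 19. Compound 17 is silylated twice (t-BuMe2SiCl, imidazole, DMF) to the bis(tert-butyldimethylsilyl) ether of 17 F7. K2CO3 in MeOH cleaves only the aryl silyl ether, giving the primary tert-butyldimethylsilyl ether of 17 F8. The formylation of step 10 then runs through the primary tert-butyldimethylsilyl ether of 18 F9 (not isolated) to the primary tert-butyldimethylsilyl ether of 19 F10, and Bu4NF gives 19.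

**Step 12.** Most likely to go wrong: Lewis acid cleavage of the ring B MOM ethers followed by closure of the prenyl group onto a freed phenol, or iodide opening of ring C at C2 through the alternative chelate with O1. The fallback removes the need for a demethylation by carrying O7 as an allyl ether; it sets out from 13 with a different ring A partner and returns at 21.
- 2,4-Dihydroxy-6-methoxybenzaldehyde F11 is allylated at the non-chelated 4-hydroxyl (allyl bromide, K2CO3, acetone) to 2-hydroxy-6-methoxy-4-(prop-2-en-1-yloxy)benzaldehyde F12.
- F12 is reduced as in step 1 to 2-(hydroxymethyl)-3-methoxy-5-(prop-2-en-1-yloxy)phenol F13 and converted as in step 2 into 3-methoxy-2-[(4-methylbenzenesulfonyl)methyl]-5-(prop-2-en-1-yloxy)phenol F14.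
- Under the conditions of step 8, F14 releases 5-methoxy-6-methylidene-3-(prop-2-en-1-yloxy)cyclohexa-2,4-dien-1-one F15 (not isolated), which is annulated with 13 (through 14) to the 7-allyloxy analogue of 16 F16.
- F16 is reduced as in step 9 to the 7-allyloxy analogue of 17 F17, formylated as in step 10 through the 7-allyloxy analogue of 18 F18 (not isolated) to the 7-allyloxy analogue of 19 F19, and closed as in step 11 to the 7-allyloxy analogue of 20 F20.
- Pd(PPh3)4 with K2CO3 in MeOH removes the allyl group through a π-allyl complex under basic conditions and gives 21.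

**Step 13.** Most likely to go wrong: acid-promoted cyclisation of the prenyl group onto the 2'- or 4'-hydroxyl, hydration of the olefin, or electrophilic hydroxymethylation of the electron-rich rings by the released one-carbon fragment. The fallback avoids Brønsted acid; it sets out from 21 and returns at 22. Me3SiOTf with 2,2'-bipyridyl in MeCN at 0 °C exchanges the aryl MOM ethers for silyl ethers through pyridinium intermediates in a base-buffered, aprotic medium and silylates the 7-hydroxyl, giving (3R)-5-methoxy-3-[3-(3-methylbut-2-en-1-yl)-2,4-bis(trimethylsilyloxy)phenyl]-7-(trimethylsilyloxy)chroman-8-carbaldehyde F21. Addition of water hydrolyses F21 to 22.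

## Further compounds

F1 | step 8 | (4R)-4-benzyl-3-{2-[2,4-bis(methoxymethoxy)-3-(3-methylbut-2-en-1-yl)phenyl]acetyl}-1,3-oxazolidin-2-one | O=C1OC[C@@H](Cc2ccccc2)N1C(=O)Cc1ccc(OCOC)c(CC=C(C)C)c1OCOC
F2 | step 8 | 2-[(tert-butyldimethylsilyl)oxy]-4,6-dimethoxybenzaldehyde | COc1cc(O[Si](C)(C)C(C)(C)C)c(C=O)c(OC)c1
F3 | step 8 | {2-[(tert-butyldimethylsilyl)oxy]-4,6-dimethoxyphenyl}methanol | COc1cc(O[Si](C)(C)C(C)(C)C)c(CO)c(OC)c1
F4 | step 8 | tert-butyl[2-(chloromethyl)-3,5-dimethoxyphenoxy]dimethylsilane | COc1cc(O[Si](C)(C)C(C)(C)C)c(CCl)c(OC)c1
F5 | step 8 | (4R)-4-benzyl-3-[(2R)-2-[2,4-bis(methoxymethoxy)-3-(3-methylbut-2-en-1-yl)phenyl]-3-{2-[(tert-butyldimethylsilyl)oxy]-4,6-dimethoxyphenyl}propanoyl]-1,3-oxazolidin-2-one | O=C1OC[C@@H](Cc2ccccc2)N1C(=O)[C@H](Cc1c(O[Si](C)(C)C(C)(C)C)cc(OC)cc1OC)c1ccc(OCOC)c(CC=C(C)C)c1OCOC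
F6 | step 8 | (2R)-2-[2,4-bis(methoxymethoxy)-3-(3-methylbut-2-en-1-yl)phenyl]-3-{2-[(tert-butyldimethylsilyl)oxy]-4,6-dimethoxyphenyl}propan-1-ol | OC[C@H](Cc1c(O[Si](C)(C)C(C)(C)C)cc(OC)cc1OC)c1ccc(OCOC)c(CC=C(C)C)c1OCOC
F0 | step 5 | none | none
F7 | step 10 | bis(tert-butyldimethylsilyl) ether of 17 (phenol and primary alcohol both silylated) | COc1cc(OC)c(C[C@@H](CO[Si](C)(C)C(C)(C)C)c2ccc(OCOC)c(CC=C(C)C)c2OCOC)c(O[Si](C)(C)C(C)(C)C)c1
F8 | step 10 | primary tert-butyldimethylsilyl ether of 17 (phenol free) | COc1cc(OC)c(C[C@@H](CO[Si](C)(C)C(C)(C)C)c2ccc(OCOC)c(CC=C(C)C)c2OCOC)c(O)c1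
F9 | step 10 | primary tert-butyldimethylsilyl ether of 18 (not isolated) | COc1cc(OC)c(C[C@@H](CO[Si](C)(C)C(C)(C)C)c2ccc(OCOC)c(CC=C(C)C)c2OCOC)c(O)c1CO
F10 | step 10 | primary tert-butyldimethylsilyl ether of 19 | COc1cc(OC)c(C[C@@H](CO[Si](C)(C)C(C)(C)C)c2ccc(OCOC)c(CC=C(C)C)c2OCOC)c(O)c1C=O
F11 | step 12 | 2,4-dihydroxy-6-methoxybenzaldehyde | COc1cc(O)cc(O)c1C=O
F12 | step 12 | 2-hydroxy-6-methoxy-4-(prop-2-en-1-yloxy)benzaldehyde | C=CCOc1cc(O)c(C=O)c(OC)c1
F13 | step 12 | 2-(hydroxymethyl)-3-methoxy-5-(prop-2-en-1-yloxy)phenol | C=CCOc1cc(O)c(CO)c(OC)c1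
F14 | step 12 | 3-methoxy-2-[(4-methylbenzenesulfonyl)methyl]-5-(prop-2-en-1-yloxy)phenol | C=CCOc1cc(O)c(CS(=O)(=O)c2ccc(C)cc2)c(OC)c1
F15 | step 12 | 5-methoxy-6-methylidene-3-(prop-2-en-1-yloxy)cyclohexa-2,4-dien-1-one (not isolated) | C=CCOC1=CC(=O)C(=C)C(OC)=C1
F16 | step 12 | (3R)-3-[2,4-bis(methoxymethoxy)-3-(3-methylbut-2-en-1-yl)phenyl]-5-methoxy-7-(prop-2-en-1-yloxy)chroman-2-one | COc1cc(OCC=C)cc2c1C[C@H](c1ccc(OCOC)c(CC=C(C)C)c1OCOC)C(=O)O2
F17 | step 12 | 2-[(2R)-2-[2,4-bis(methoxymethoxy)-3-(3-methylbut-2-en-1-yl)phenyl]-3-hydroxypropyl]-3-methoxy-5-(prop-2-en-1-yloxy)phenol | C=CCOc1cc(OC)c(C[C@@H](CO)c2ccc(OCOC)c(CC=C(C)C)c2OCOC)c(O)c1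
F18 | step 12 | 2-[(2R)-2-[2,4-bis(methoxymethoxy)-3-(3-methylbut-2-en-1-yl)phenyl]-3-hydroxypropyl]-6-(hydroxymethyl)-3-methoxy-5-(prop-2-en-1-yloxy)phenol (not isolated) | C=CCOc1cc(OC)c(C[C@@H](CO)c2ccc(OCOC)c(CC=C(C)C)c2OCOC)c(O)c1CO
F19 | step 12 | 3-[(2R)-2-[2,4-bis(methoxymethoxy)-3-(3-methylbut-2-en-1-yl)phenyl]-3-hydroxypropyl]-2-hydroxy-4-methoxy-6-(prop-2-en-1-yloxy)benzaldehyde | C=CCOc1cc(OC)c(C[C@@H](CO)c2ccc(OCOC)c(CC=C(C)C)c2OCOC)c(O)c1C=O
F20 | step 12 | (3R)-3-[2,4-bis(methoxymethoxy)-3-(3-methylbut-2-en-1-yl)phenyl]-5-methoxy-7-(prop-2-en-1-yloxy)chroman-8-carbaldehyde | COc1cc(OCC=C)c(C=O)c2c1C[C@H](c1ccc(OCOC)c(CC=C(C)C)c1OCOC)CO2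
F21 | step 13 | (3R)-5-methoxy-3-[3-(3-methylbut-2-en-1-yl)-2,4-bis(trimethylsilyloxy)phenyl]-7-(trimethylsilyloxy)chroman-8-carbaldehyde | COc1cc(O[Si](C)(C)C)c(C=O)c2c1C[C@H](c1ccc(O[Si](C)(C)C)c(CC=C(C)C)c1O[Si](C)(C)C)CO2
A1 | alternative 1 | (3R)-3-[2-hydroxy-3-(3-methylbut-2-en-1-yl)-4-(triisopropylsilyloxy)phenyl]-5,7-dimethoxychroman | COc1cc(OC)cc2c1C[C@H](c1ccc(O[Si](C(C)C)(C(C)C)C(C)C)c(CC=C(C)C)c1O)CO2
A2 | alternative 1 | (E)-1-diazo-4-[(3R)-5,7-dimethoxychroman-3-yl]but-3-en-2-one | COc1cc(OC)cc2c1C[C@H](/C=C/C(=O)C=[N+]=[N-])CO2
A3 | alternative 1 | triisopropyl[(5-methylhex-4-en-1-yn-1-yl)oxy]silane | CC(C)=CCC#CO[Si](C(C)C)(C(C)C)C(C)C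
A4 | alternative 2 | cis-fused 1,3-dimethoxy-10-(3-methylbut-2-en-1-yl)-9-(triisopropylsilyloxy)pterocarpan, C3 as in 22 | COc1cc(OC)cc2c1[C@H]1[C@H](c3ccc(O[Si](C(C)C)(C(C)C)C(C)C)c(CC=C(C)C)c3O1)CO2
A5 | alternative 2 | 5,7-dimethoxy-2H-chromene | COc1cc(OC)c2C=CCOc2c1
A6 | alternative 2 | 6-iodo-2-(3-methylbut-2-en-1-yl)-3-(triisopropylsilyloxy)phenol | Oc1c(I)ccc(O[Si](C(C)C)(C(C)C)C(C)C)c1CC=C(C)C
A7 | alternative 3 | (3R)-3-[2,4-bis(methoxymethoxy)-3-(3-methylbut-2-en-1-yl)phenyl]-2,7-dihydroxy-5-methoxychroman-8-carbaldehyde (both C2 epimers) | COc1cc(O)c(C=O)c2c1C[C@H](c1ccc(OCOC)c(CC=C(C)C)c1OCOC)C(O)O2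
A8 | alternative 3 | 2,6-dihydroxy-4-methoxybenzaldehyde | COc1cc(O)c(C=O)c(O)c1
A9 | alternative 3 | 2-[2,4-bis(methoxymethoxy)-3-(3-methylbut-2-en-1-yl)phenyl]prop-2-enal | C=C(C=O)c1ccc(OCOC)c(CC=C(C)C)c1OCOC
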